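**Retrosynthetic overview**
1. Target 15 ⇒ C2-symmetric 2-alkylresorcinol bis-MOM ether 8 + cinnamoyl Weinreb amide 12. One ortho-lithiation/acylation desymmetrizes the ring and installs the whole E-enone; acid in the same flask frees the three phenols.
2. 8 ⇒ aryl epoxide 7 by epoxide-to-allylic-alcohol isomerization (tertiary C–O broken, carbinol C–O kept).
3. 7 ⇒ C2-lithiated resorcinol bis-MOM ether (from resorcinol) + epoxyneryl tosylate 5 (Sharpless epoxidation of nerol; this sets the only stereocentre).
4. 12 ⇒ 4-hydroxybenzaldehyde + Weinreb phosphonate 10 (Horner–Wadsworth–Emmons).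
5. No ring is built: ring A comes from resorcinol and ring B from 4-hydroxybenzaldehyde; the only ring made is the transient oxirane.

Assumption: the target is the (R)-carbinol encoded in the SMILES; its enantiomeric purity is that of the tartrate-controlled epoxidation (about 90–94% ee expected), carried through unchanged.

**Route**

Step 1
Reactants: 1 resorcinol
Product: 2 1,3-bis(methoxymethoxy)benzene
Conditions: NaH (2.2 equiv), MOMCl (2.2 equiv), DMF, 0 °C → rt
Reagents that add atoms: chloromethyl methyl ether (MOMCl), COCCl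
Why: Williamson O-alkylation of both phenoxides gives the symmetric bis-acetal, whose OMOM groups later direct ortho-lithiation and are removed by mild acid.

Step 2
Reactants: 3 nerol
Product: 5 [(2R,3S)-3-methyl-3-(4-methylpent-3-en-1-yl)oxiran-2-yl]methyl 4-methylbenzenesulfonate, via (2R,3S)-2,3-epoxynerol 4 (not isolated)
Conditions: Ti(OiPr)4 (5 mol %), D-(−)-diisopropyl tartrate (7 mol %), t-BuOOH (1.5 equiv), 4 Å MS, CH2Cl2, −20 °C; then P(OMe)3; Et3N, DMAP (cat.), TsCl, −20 → 0 °C
Reagents that add atoms: tert-butyl hydroperoxide, CC(C)(C)OO; 4-toluenesulfonyl chloride (TsCl), Cc1ccc(cc1)S(Cl)(=O)=O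
Why: Katsuki–Sharpless asymmetric epoxidation with the D-(−)-tartrate catalyst gives the (2R,3S)-epoxide (the L-(+)-tartrate gives 2S,3R), which fixes the future carbinol carbon as R, and in situ tosylation of the epoxy alcohol follows directly.

Step 3
Reactants: 2 1,3-bis(methoxymethoxy)benzene; 5 epoxyneryl tosylate
Product: 7 (2S,3R)-3-{[2,6-bis(methoxymethoxy)phenyl]methyl}-2-methyl-2-(4-methylpent-3-en-1-yl)oxirane, via 2-lithio-1,3-bis(methoxymethoxy)benzene 6 (not isolated)
Conditions: n-BuLi (1.1 equiv), THF, 0 °C → rt; CuI (10 mol %), then 5, −40 → 0 °C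
Reagents that add atoms: none
Why: Directed ortho-metalation between the two OMOM groups gives the C2 aryllithium, which displaces the primary tosylate (copper-catalysed SN2) without touching either epoxide C–O bond, so both stereocentres are carried over (the descriptors change only through ring renumbering).

Step 4
Reactants: 7 aryl epoxide
Product: 8 (2R)-1-[2,6-bis(methoxymethoxy)phenyl]-7-methyl-3-methylideneoct-6-en-2-ol
Conditions: diethylaluminium 2,2,6,6-tetramethylpiperidide Et2Al(TMP) (4 equiv; from 2,2,6,6-tetramethylpiperidine, n-BuLi, Et2AlCl), toluene, 0 °C → rt; H2O work-up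
Reagents that add atoms: none
Why: Yamamoto–Nozaki epoxide-to-allylic-alcohol isomerization: aluminium binds the epoxide oxygen and the hindered amide removes, syn, a proton of the methyl group cis to the ring hydrogen (the nerol-derived epoxide places CH3 there) as the tertiary C–O bond breaks, while the secondary C–O bond is untouched and the R carbinol is retained.

Step 5
Reactants: 9 4-hydroxybenzaldehyde; 10 diethyl [2-(methoxy(methyl)amino)-2-oxoethyl]phosphonate
Product: 12 (2E)-N-methoxy-3-[4-(methoxymethoxy)phenyl]-N-methylprop-2-enamide, via 4-(methoxymethoxy)benzaldehyde 11 (not isolated)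
Conditions: NaH (1.05 equiv), MOMCl (1.05 equiv), THF/DMF, 0 °C → rt; then added to 10 + NaH (1.1 equiv), THF, 0 °C → rt
Reagents that add atoms: chloromethyl methyl ether (MOMCl), COCCl
Why: Phenol O-alkylation followed in the same flask by Horner–Wadsworth–Emmons olefination with the stabilised phosphonate anion gives the E-configured Weinreb cinnamamide.

Step 6
Reactants: 8 symmetric bis-MOM allylic alcohol; 12 Weinreb cinnamamide
Product: 15 (2E)-1-{2,4-dihydroxy-3-[(2R)-2-hydroxy-7-methyl-3-methylideneoct-6-en-1-yl]phenyl}-3-(4-hydroxyphenyl)prop-2-en-1-one, via dilithio alkoxide 13 (not isolated), via tris-MOM chalcone 14 (not isolated)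
Conditions: s-BuLi (2.3 equiv), TMEDA, THF, −78 → −40 °C; 12 (1.2 equiv), −78 → 0 °C; then HCl in MeOH (1.25 M, excess), 0 °C → rt
Reagents that add atoms: none
Why: After alkoxide formation, MOM-directed ortho-lithiation at one of the two equivalent ring positions and Weinreb ketone synthesis with 12 (1,2-addition, chelated tetrahedral adduct) break the ring symmetry and install the complete E-enone in one C–C bond formation, and methanolic HCl then collapses the adduct and transacetalizes the three MOM ethers without involving the carbinol stereocentre.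

**Compound list**
1 | resorcinol (benzene-1,3-diol) | Oc1cccc(O)c1 | starting material
2 | 1,3-bis(methoxymethoxy)benzene | COCOc1cccc(OCOC)c1 | intermediate
3 | nerol, (2Z)-3,7-dimethylocta-2,6-dien-1-ol | CC(C)=CCC/C(C)=C\CO | starting material
4 | (2R,3S)-2,3-epoxynerol, [(2R,3S)-3-methyl-3-(4-methylpent-3-en-1-yl)oxiran-2-yl]methanol | OC[C@H]1O[C@@]1(C)CCC=C(C)C | intermediate
5 | [(2R,3S)-3-methyl-3-(4-methylpent-3-en-1-yl)oxiran-2-yl]methyl 4-methylbenzenesulfonate | Cc1ccc(cc1)S(=O)(=O)OC[C@H]1O[C@@]1(C)CCC=C(C)C | intermediate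
6 | 2-lithio-1,3-bis(methoxymethoxy)benzene | [Li]c1c(OCOC)cccc1OCOC | intermediate
7 | (2S,3R)-3-{[2,6-bis(methoxymethoxy)phenyl]methyl}-2-methyl-2-(4-methylpent-3-en-1-yl)oxirane (ring CH carbon R, quaternary carbon S) | COCOc1cccc(OCOC)c1C[C@H]1O[C@@]1(C)CCC=C(C)C | intermediate
8 | (2R)-1-[2,6-bis(methoxymethoxy)phenyl]-7-methyl-3-methylideneoct-6-en-2-ol | C=C(CCC=C(C)C)[C@H](O)Cc1c(OCOC)cccc1OCOC | intermediate
9 | 4-hydroxybenzaldehyde | O=Cc1ccc(O)cc1 | starting material
10 | diethyl [2-(methoxy(methyl)amino)-2-oxoethyl]phosphonate | CCOP(=O)(OCC)CC(=O)N(C)OC | starting material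
11 | 4-(methoxymethoxy)benzaldehyde | COCOc1ccc(C=O)cc1 | intermediate
12 | (2E)-N-methoxy-3-[4-(methoxymethoxy)phenyl]-N-methylprop-2-enamide | COCOc1ccc(/C=C/C(=O)N(C)OC)cc1 | intermediate
13 | lithium (2R)-1-[3-lithio-2,6-bis(methoxymethoxy)phenyl]-7-methyl-3-methylideneoct-6-en-2-olate | C=C(CCC=C(C)C)[C@H](O[Li])Cc1c(OCOC)ccc([Li])c1OCOC | intermediate
14 | (2E)-1-{3-[(2R)-2-hydroxy-7-methyl-3-methylideneoct-6-en-1-yl]-2,4-bis(methoxymethoxy)phenyl}-3-[4-(methoxymethoxy)phenyl]prop-2-en-1-one | C=C(CCC=C(C)C)[C@H](O)Cc1c(OCOC)ccc(C(=O)/C=C/c2ccc(OCOC)cc2)c1OCOC | intermediate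
15 | (2E)-1-{2,4-dihydroxy-3-[(2R)-2-hydroxy-7-methyl-3-methylideneoct-6-en-1-yl]phenyl}-3-(4-hydroxyphenyl)prop-2-en-1-one | C=C(CCC=C(C)C)[C@H](O)Cc1c(O)ccc(C(=O)/C=C/c2ccc(O)cc2)c1O | target

**Totals**
Total step count: 6. Longest linear sequence: 4 steps (1 → 2 → 7 → 8 → 15, or 3 → 5 → 7 → 8 → 15).

**Steps most likely to fail, with fallbacks**

Step 4 (regiochemistry of the isomerization). The base could instead remove a benzylic proton, giving the styrenyl tertiary alcohol, or a chain CH2 proton, giving the internal alkene. The fallback sets out from 7 and comes back at 8, and replaces the base-induced elimination by a radical opening that uses no base. Titanocene chloride Cp2TiCl (trivalent titanium, made from Cp2TiCl2 and Mn dust, THF, rt) cleaves the tertiary C–O bond homolytically. The tertiary radical loses a β-hydrogen to a second Cp2TiCl, mainly from the methyl group, to give the exocyclic methylene alcohol 8. The benzylic position is never deprotonated and the carbinol C–O bond is again untouched. No new compound is made (F0).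

Step 6 (dilithiation, cinnamoyl transfer and in-flask deprotection). The alkoxide could direct lithiation elsewhere, the aryllithium could add 1,4 to 12, or the acid stage could damage the allylic alcohol and the alkenes. The fallback sets out from 8 and comes back at 14, building the enone in two stages. Dilithio alkoxide 13 is quenched with N-methoxy-N-methylacetamide to give 1-{3-[(2R)-2-hydroxy-7-methyl-3-methylideneoct-6-en-1-yl]-2,4-bis(methoxymethoxy)phenyl}ethan-1-one F4. Claisen–Schmidt condensation of F4 with 11 (isolated after the first stage of step 5; KOH, EtOH, rt) gives 14. Isolated 14 is then deprotected in a separate operation with methanolic HCl at 0 °C to reach 15.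

Step 3 (aryllithium against epoxy tosylate). The hindered aryllithium could attack sulfur or the epoxide. The fallback sets out from 2 and comes back at 8, so steps 2 to 4 are not needed and the stereocentre is set by a chiral catalyst instead.
- 2 is lithiated as before to 6 and opened with ethylene oxide to give 2-[2,6-bis(methoxymethoxy)phenyl]ethan-1-ol F1.
- Dess–Martin oxidation of F1 gives [2,6-bis(methoxymethoxy)phenyl]acetaldehyde F2.
- Commercial 6-methylhept-5-en-2-one is converted through its kinetic enolate (lithium diisopropylamide, PhNTf2, THF, −78 °C) into 6-methylhepta-1,5-dien-2-yl trifluoromethanesulfonate F3.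
- Catalytic asymmetric Nozaki–Hiyama–Kishi coupling of F2 with F3 (CrCl2 and NiCl2 catalysts, chiral sulfonamide–oxazoline ligand, Mn, Cp2ZrCl2, LiCl, MeCN) gives 8. The ligand enantiomer is chosen to deliver the R alcohol.

**Further compounds**
F1 | step 3 | 2-[2,6-bis(methoxymethoxy)phenyl]ethan-1-ol | COCOc1cccc(OCOC)c1CCO
F2 | step 3 | [2,6-bis(methoxymethoxy)phenyl]acetaldehyde | COCOc1cccc(OCOC)c1CC=O
F3 | step 3 | 6-methylhepta-1,5-dien-2-yl trifluoromethanesulfonate | C=C(CCC=C(C)C)OS(=O)(=O)C(F)(F)F
F0 | step 4 | none | none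
F4 | step 6 | 1-{3-[(2R)-2-hydroxy-7-methyl-3-methylideneoct-6-en-1-yl]-2,4-bis(methoxymethoxy)phenyl}ethan-1-one | C=C(CCC=C(C)C)[C@H](O)Cc1c(OCOC)ccc(C(C)=O)c1OCOC
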